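Initiator still left over at the end of a flask has begun no chain, and two chemists dispute how much of it cedar and alder leave.

in all of them: initiator 2.5 mM

| run | free monomer | remark | time |
|---|---|---|---|
| blue | 0.075 M (fed, over 12 h) | run made earlier; the fed solution adds 1.0 times the starting volume |  |
| cedar | 0.050 M (fed, over 12 h) | the fed solution adds 1.0 times the starting volume | 6.0 d |
| alder | 0.050 M (fed, over 4.0 h) | the fed solution adds 1.0 times the starting volume | 6.0 d |

blue run (percent of the free monomer charged)

| time / h | monomer in chains / % | free monomer / % |
|---|---|---|
| 1.00 | 0 | 8.4 |
| 2.00 | 0 | 16.5 |
| 3.00 | 0.9 | 23.3 |
| 5.00 | 3.0 | 39.6 |
| 8.00 | 8.2 | 57.8 |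
| 15.0 | 27.9 | 70.2 |

(each reading ± 1 percentage point)

* which of the two ends with the longer chains by the average number of monomer units in a chain (chains begun, living or dead) ("neither" if they lie within 10%) (cedar / alder / neither)
* average number of monomer units in a chain (chains begun, living or dead) at the end, cedar
* average number of monomer units in a chain (chains begun, living or dead) at the end, alder

- amounts are per litre of the starting volume; all of the dose is in the solution fed
- the average divides the monomer in chains by the number of chains begun, living and dead together
- the earlier runs do not show the number of chains; that part of a forecast is a guess
- percentages count the whole charge, also what has not yet gone in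

In blue, free monomer and monomer in chains together hold 98.1% of the charge at 15.0 h, so within the scatter nothing is lost. The count of chains is not read, so both sides reckon with 20.0 for cedar and alder, the charge ratio, the free monomer charged per initiator charged. If a fraction f of the initiator has begun chains and the charge ends up in chains, the average length is the ratio over f.

The first chemist takes f near 1, which gives 20.0 for both flasks. The second points to blue's slow start, with 0% in chains at 2.00 h and 27.9% at 15.0 h. She holds that thinly fed free monomer may be gone with much initiator unused. At f of 0.5 the length would be 40.0, and f might differ between the two feeds.

The forecast sides with the first: neither, with 21 for cedar and 21 for alder, above my 20.0 to allow for surviving initiator. Its ground: “both the chains begun and the monomer used depend on the same integral, so feed time scarcely matters”.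

The simulation gives neither, with 20.4 for cedar and 20.4 for alder.

    free monomer + initiator → living end + monomer in chains (k = 0.00161 L mol⁻¹ s⁻¹)
    free monomer + living end → monomer in chains + living end, rate k2*[living end]*[free monomer] (k = 0.0116 L mol⁻¹ s⁻¹)
    monomer in chains → over-reaction product (k = 1.55 × 10⁻⁸ s⁻¹)

In cedar f is 97.3%, and the ratio, times the 99.2% in chains, over f gives 20.4. Cedar is not quite at rest at 6.0 d. By 60.0 d monomer in chains falls to 92.4% and over-reaction product rises from 0.636% to 7.57%, a slow step with a half-life of 520 d, long against the time. The length then reads 19.0, and alder's 19.0.

The second chemist's region shows in the neighbour, alder with 0.013 M of free monomer, where the charge ratio gives 5.20. That flask ends at 6.92, longer than the ratio, with 26% of its initiator left over.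

(The numbers in the tables were computed for substances that don't exist, and the scatter is random.)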